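**Retrosynthetic overview**
- Numbering: linker C1(=CH2)=C2–C3H2; ring A C4 (CH on C3), C5 (CH bearing the isopropenyl group), C9, C10, C11 (C(CH3)OH), C12 (CHOH); ring B C13 (CH on C2), C14, C15, C16 (C(CH3)OH), C17 (CHBr), C18.
- The strategy rests on ring A: the trans carbon substituents on C4 and C5 sit beside oxygen-bearing C12 and methyl-bearing C11, the retron of a [4+2] adduct. Cutting C4–C12 and C5–C9 gives an (E)-enal dienophile (C3, C4, C5, acetyl as masked isopropenyl) and a 1-acetoxy-2-methylbutadiene (C12, C11, C10, C9).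
- After the cycloaddition the C3 carboxyl delivers the C11 oxygen (iodolactonisation), C12 is reset through its ketone, and C3 becomes an alkylzinc that is coupled to C2 of a ring B alkenyl triflate (C2–C3 disconnection).
- Ring B is carried from enantiopure cyclohex-3-ene-1-carboxylic acid; its cis bromohydrin comes from methyl addition to an alpha-bromo ketone, followed by equilibration at C13.
- Ring order: ring A is formed in step 3, ring B is present from step 13, and the two rings are joined in step 21.

Key step: step 3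

Remark: diene 2 is used as the E/Z mixture from step 1, since only the (E) isomer can reach the s-cis geometry needed in step 3.
Remark: acid 16 is taken as a commercial, enantiopure building block.

Step 1
Reactants: 1 (E)-2-methylbut-2-enal (tiglic aldehyde)
Product: 2 (E)-1-acetoxy-2-methylbuta-1,3-diene
Conditions: isopropenyl acetate (excess), p-TsOH·H2O (cat.), hydroquinone (cat.), 95 °C, acetone distilled off
Reagents that add atoms: isopropenyl acetate, CC(=C)OC(C)=O
Why: Acid-catalysed enol ester exchange; gamma-deprotonation of the activated enal gives the conjugated dienol, which is trapped as its acetate (standard preparation of 1-acyloxydienes from enals).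

Step 2
Reactants: 3 2-methylfuran
Product: 5 (E)-4-oxopent-2-enal, via (Z)-4-oxopent-2-enal 4 (not isolated)
Conditions: NBS, NaHCO3, acetone/H2O (10:1), −20 °C; then pyridine (cat.), rt
Reagents that add atoms: water, O
Why: Oxidative ring opening of the furan (bromination at C5, hydrolysis) gives the cis ene-dicarbonyl, which pyridine isomerises to the more stable (E) isomer by reversible conjugate addition.

Step 3
Reactants: 2 (E)-1-acetoxy-2-methylbuta-1,3-diene; 5 (E)-4-oxopent-2-enal
Product: 6 (1R,5S,6R)-5-acetyl-6-formyl-2-methylcyclohex-2-en-1-yl acetate (C4 formyl and C5 acetyl trans, C12 acetate cis to formyl)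
Conditions: (5S)-5-benzyl-2,2,3-trimethylimidazolidin-4-one hydrochloride (20 mol %), MeCN/H2O (95:5), −20 °C
Reagents that add atoms: none
Why: The amine salt condenses with the aldehyde of 5 to give the (E)-iminium ion, whose lowered LUMO undergoes a concerted, asynchronous [4+2] cycloaddition with s-cis 2; the closest known reaction type is the imidazolidinone-salt-catalysed enantioselective Diels–Alder reaction of enals with 1-acyloxybutadienes. Ring A closes in the [4+2] mode (six-membered, suprafacial on both partners) by forming C4–C12 and C5–C9. C4 and C5 are set in absolute terms by the benzyl group of the (5S) catalyst, which covers one face of the iminium so that the diene should add to the si face of both carbons, and their trans relation follows from the (E) geometry of 5; C12 is set by the endo orientation of the iminium and is provisional, since steps 9 and 10 reset it. The step needs ortho regiochemistry, which the 1-acetoxy group secures by making the unsubstituted terminus C9 the nucleophilic end that bonds to C5, the carbon beta to the iminium. It also needs the catalysed path to outrun the background reaction of the doubly activated dienophile, which the low temperature and the selective condensation at the aldehyde should secure; endo/exo leakage is harmless because both adducts converge at dione 12.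

Step 4
Reactants: 6 (1R,5S,6R)-5-acetyl-6-formyl-2-methylcyclohex-2-en-1-yl acetate
Product: 7 (1R,2R,6S)-2-acetoxy-6-acetyl-3-methylcyclohex-3-ene-1-carboxylic acid
Conditions: NaClO2, NaH2PO4, 2-methyl-2-butene, t-BuOH/H2O, 0 °C to rt
Reagents that add atoms: sodium chlorite, [Na+].[O-]Cl=O
Why: Pinnick oxidation converts only the aldehyde under mildly acidic conditions, so the beta-acetoxy group is not eliminated and the ketone, acetate and ring alkene (protected by the hypochlorite scavenger) survive.

Step 5
Reactants: 7 (1R,2R,6S)-2-acetoxy-6-acetyl-3-methylcyclohex-3-ene-1-carboxylic acid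
Product: 8 (1R,2R,6S)-6-acetyl-2-hydroxy-3-methylcyclohex-3-ene-1-carboxylic acid
Conditions: LiOH, THF/H2O, 0 °C to rt; then 1 M HCl to pH 3
Reagents that add atoms: none
Why: Ester saponification frees the C12 hydroxyl before any lactone is present; C4 (carboxylate alpha-carbon) is not acidic and C5 already has the thermodynamic trans-diequatorial arrangement.

Step 6
Reactants: 8 (1R,2R,6S)-6-acetyl-2-hydroxy-3-methylcyclohex-3-ene-1-carboxylic acid
Product: 9 (1R,2S,4R,5R,8R)-2-acetyl-8-hydroxy-4-iodo-5-methyl-6-oxabicyclo[3.2.1]octan-7-one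
Conditions: I2, NaHCO3, MeCN/H2O, 0 °C, dark
Reagents that add atoms: iodine, II
Why: Iodolactonisation of a gamma,delta-unsaturated acid; the axial C3 carboxylate opens the iodonium ion at the tertiary carbon C11 from its own face, so the C11–O bond is formed cis to C3 (the C11 configuration of the target) with iodine trans on C10.

Step 7
Reactants: 9 (1R,2S,4R,5R,8R)-2-acetyl-8-hydroxy-4-iodo-5-methyl-6-oxabicyclo[3.2.1]octan-7-one
Product: 10 (1R,2S,5S,8R)-2-acetyl-8-hydroxy-5-methyl-6-oxabicyclo[3.2.1]octan-7-one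
Conditions: Bu3SnH, AIBN (cat.), benzene, 80 °C
Reagents that add atoms: none
Why: Radical dehalogenation replaces the C10 iodine by hydrogen without touching the lactone, ketone or alcohol, and no stereocenter is affected.

Step 8
Reactants: 10 (1R,2S,5S,8R)-2-acetyl-8-hydroxy-5-methyl-6-oxabicyclo[3.2.1]octan-7-one
Product: 11 (1R,2S,5S,8R)-8-hydroxy-5-methyl-2-(prop-1-en-2-yl)-6-oxabicyclo[3.2.1]octan-7-one
Conditions: Zn, CH2Br2, TiCl4, THF, 0 °C (pre-formed reagent); then 10, CH2Cl2, 0 °C to rt
Reagents that add atoms: dibromomethane, BrCBr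
Why: Lombardo methylenation is non-basic, so the axial C5 acetyl group is converted to isopropenyl without epimerisation, and it leaves the lactone carbonyl alone.

Step 9
Reactants: 11 (1R,2S,5S,8R)-8-hydroxy-5-methyl-2-(prop-1-en-2-yl)-6-oxabicyclo[3.2.1]octan-7-one
Product: 12 (1R,2S,5S)-5-methyl-2-(prop-1-en-2-yl)-6-oxabicyclo[3.2.1]octane-7,8-dione
Conditions: DMP, NaHCO3, CH2Cl2, 0 °C to rt; used crude
Reagents that add atoms: none
Why: Dess–Martin oxidation removes the provisional C12 stereocenter; the beta-keto lactone cannot enolise because C4 is a bridgehead, and it is carried on without purification to avoid hydrolytic ring opening.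

Step 10
Reactants: 12 (1R,2S,5S)-5-methyl-2-(prop-1-en-2-yl)-6-oxabicyclo[3.2.1]octane-7,8-dione
Product: 13 (1S,2S,3S,4S)-3-(hydroxymethyl)-1-methyl-4-(prop-1-en-2-yl)cyclohexane-1,2-diol
Conditions: LiAlH4, THF, −78 °C to rt; then H2O, 15% aq. NaOH
Reagents that add atoms: none
Why: Hydride reduction of ketone and lactone. In the bicycle the C12 carbonyl is attacked from the lactone side, because the other face is blocked by the axial isopropenyl group; if the lactone opens first, axial attack anti to the axial C11 methyl gives the same result. Both paths give the equatorial C12 hydroxyl, trans to the C11 hydroxyl and to C3.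

Step 11
Reactants: 13 (1S,2S,3S,4S)-3-(hydroxymethyl)-1-methyl-4-(prop-1-en-2-yl)cyclohexane-1,2-diol
Product: 14 (1S,2S,3R,4S)-3-(iodomethyl)-1-methyl-4-(prop-1-en-2-yl)cyclohexane-1,2-diol
Conditions: I2, PPh3, imidazole, THF, 0 °C
Reagents that add atoms: iodine, II
Why: Appel-type iodination is selective for the primary alcohol over the hindered secondary and the tertiary hydroxyl; the product is silylated at once.

Step 12
Reactants: 14 (1S,2S,3R,4S)-3-(iodomethyl)-1-methyl-4-(prop-1-en-2-yl)cyclohexane-1,2-diol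
Product: 15 [(1S,2S,3R,4S)-3-(iodomethyl)-1-methyl-4-(prop-1-en-2-yl)cyclohexane-1,2-diyl]bis(oxy)bis(triethylsilane)
Conditions: TESOTf, 2,6-lutidine, CH2Cl2, −78 to 0 °C
Reagents that add atoms: triethylsilyl trifluoromethanesulfonate, CC[Si](CC)(CC)OS(=O)(=O)C(F)(F)F
Why: The silyl triflate caps both the secondary and the tertiary hydroxyl, which removes the acidic protons before the organozinc is made.

Step 13
Reactants: 16 (S)-cyclohex-3-ene-1-carboxylic acid
Product: 17 (1S,4S,5S)-4-bromo-6-oxabicyclo[3.2.1]octan-7-one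
Conditions: NBS, CH2Cl2, 0 °C to rt, dark
Reagents that add atoms: N-bromosuccinimide, O=C1CCC(=O)N1Br
Why: Bromolactonisation; the carboxylate opens the bromonium ion at C17 on its own face (gamma-lactone), placing bromine trans on C16 and thereby encoding the C13 configuration into the C16/C17 pair.

Step 14
Reactants: 17 (1S,4S,5S)-4-bromo-6-oxabicyclo[3.2.1]octan-7-one
Product: 19 [(1S,3S,6R)-7-oxabicyclo[4.1.0]heptan-3-yl](morpholin-4-yl)methanone, via bromohydrin amide 18 (not isolated)
Conditions: morpholine (1.5 equiv), THF, 40 °C; then K2CO3, MeOH, rt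
Reagents that add atoms: morpholine, C1COCCN1
Why: Aminolysis of the strained lactone frees the C17 hydroxyl, which displaces the anti C16 bromide in base to give the epoxide cis to the amide (intramolecular Williamson closure).

Step 15
Reactants: 19 [(1S,3S,6R)-7-oxabicyclo[4.1.0]heptan-3-yl](morpholin-4-yl)methanone
Product: 20 [(1S,3R,4R)-3-bromo-4-hydroxycyclohexyl](morpholin-4-yl)methanone
Conditions: 48% aq. HBr, THF, 0 °C
Reagents that add atoms: hydrogen bromide, Br
Why: Trans-diaxial (Fürst–Plattner) epoxide opening with the amide equatorial places bromide on C17 with inversion and leaves the hydroxyl on C16; the amide lies on the epoxide face and cannot take part.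

Step 16
Reactants: 20 [(1S,3R,4R)-3-bromo-4-hydroxycyclohexyl](morpholin-4-yl)methanone
Product: 21 (2R,4S)-2-bromo-4-(morpholine-4-carbonyl)cyclohexan-1-one
Conditions: DMP, NaHCO3, CH2Cl2, 0 °C to rt; used at once
Reagents that add atoms: none
Why: Buffered Dess–Martin oxidation gives the alpha-bromo ketone with the bromine axial and trans to the equatorial amide, without enolisation at C17.

Step 17
Reactants: 21 (2R,4S)-2-bromo-4-(morpholine-4-carbonyl)cyclohexan-1-one
Product: 22 1-[(1S,3R,4S)-3-bromo-4-hydroxy-4-methylcyclohexyl]ethan-1-one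
Conditions: MeMgBr (3.5 equiv), THF, −78 °C, then 0 °C to rt; aq. NH4Cl
Reagents that add atoms: methylmagnesium bromide, C[Mg]Br
Why: Grignard addition to an alpha-bromo ketone under Cornforth/polar Felkin–Anh control: methyl enters axially anti to the axial C–Br bond, giving the cis bromohydrin (C16 S, hydroxyl cis to bromine); the excess reagent then converts the morpholine amide into the methyl ketone through its stable tetrahedral adduct.

Step 18
Reactants: 22 1-[(1S,3R,4S)-3-bromo-4-hydroxy-4-methylcyclohexyl]ethan-1-one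
Product: 23 1-[(1R,3R,4S)-3-bromo-4-hydroxy-4-methylcyclohexyl]ethan-1-one
Conditions: p-TsOH·H2O (cat.), CHCl3, 40 °C; minor epimer separated and resubmitted
Reagents that add atoms: none
Why: Acid-catalysed enolisation toward the more substituted carbon C13 equilibrates the two epimers; the (1R) epimer can hold acetyl, bromine and methyl equatorial with only the hydroxyl axial and should therefore dominate, while the neutral enol avoids alkylation by the C17 bromide.

Step 19
Reactants: 23 1-[(1R,3R,4S)-3-bromo-4-hydroxy-4-methylcyclohexyl]ethan-1-one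
Product: 24 1-[(1R,3R,4S)-3-bromo-4-methyl-4-(trimethylsilyloxy)cyclohexyl]ethan-1-one
Conditions: N-(trimethylsilyl)imidazole, CH2Cl2, rt
Reagents that add atoms: N-(trimethylsilyl)imidazole, C[Si](C)(C)n1ccnc1
Why: The silylimidazole caps the tertiary alcohol without base or Lewis acid, so the ketone is not enolised and C13 is not disturbed.

Step 20
Reactants: 24 1-[(1R,3R,4S)-3-bromo-4-methyl-4-(trimethylsilyloxy)cyclohexyl]ethan-1-one
Product: 25 1-[(1R,3R,4S)-3-bromo-4-methyl-4-(trimethylsilyloxy)cyclohexyl]ethenyl trifluoromethanesulfonate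
Conditions: KHMDS, THF, −78 °C; then Comins' reagent, −78 to −40 °C
Reagents that add atoms: N-(5-chloropyridin-2-yl)-1,1,1-trifluoro-N-(trifluoromethylsulfonyl)methanesulfonamide, FC(F)(F)S(=O)(=O)N(c1ccc(Cl)cn1)S(=O)(=O)C(F)(F)F
Why: Kinetic deprotonation at the methyl group and O-triflation give the 1,1-disubstituted alkenyl triflate; the equatorial bromide has no anti-periplanar hydrogen and lies on the same face as the side chain, so neither elimination nor internal alkylation should intervene.

Step 21
Reactants: 15 [(1S,2S,3R,4S)-3-(iodomethyl)-1-methyl-4-(prop-1-en-2-yl)cyclohexane-1,2-diyl]bis(oxy)bis(triethylsilane); 25 1-[(1R,3R,4S)-3-bromo-4-methyl-4-(trimethylsilyloxy)cyclohexyl]ethenyl trifluoromethanesulfonate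
Product: 27 tris-silyl ether of the target (C11 and C12 as triethylsilyl ethers, C16 as trimethylsilyl ether), via alkylzinc iodide 26 (not isolated)
Conditions: 15, Zn dust (activated with 1,2-dibromoethane and Me3SiCl), LiCl, THF, 40 °C; then 25, PdCl2(dppf) (5 mol %, dppf = 1,1'-bis(diphenylphosphino)ferrocene), THF/NMP, 50 °C
Reagents that add atoms: none
Why: Negishi coupling: zinc inserts into the primary C–I bond and the palladium catalyst joins the sp3 carbon C3 to the alkenyl triflate carbon C2; the secondary bromide and the silyl ethers are inert to alkylzinc iodides, and the bidentate diphosphine suppresses beta-hydride elimination.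

Step 22
Reactants: 27 tris-silyl ether of the target
Product: 28 (1S,2S,3R,4S)-3-{2-[(1R,3R,4S)-3-bromo-4-hydroxy-4-methylcyclohexyl]prop-2-en-1-yl}-1-methyl-4-(prop-1-en-2-yl)cyclohexane-1,2-diol (CNP0422107.2)
Conditions: HF·pyridine, pyridine, THF, 0 °C to rt
Reagents that add atoms: none
Why: Buffered fluoride cleaves the three silyl ethers without touching the bromide, the two 1,1-disubstituted alkenes or the tertiary alcohols.

**Compound list**
1 | (E)-2-methylbut-2-enal | C/C=C(\C)C=O | starting material
2 | (E)-1-acetoxy-2-methylbuta-1,3-diene | CC(=O)O/C=C(\C)C=C | intermediate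
3 | 2-methylfuran | Cc1ccco1 | starting material
4 | (Z)-4-oxopent-2-enal | O=C/C=C\C(C)=O | intermediate
5 | (E)-4-oxopent-2-enal | O=C/C=C/C(C)=O | intermediate
6 | (1R,5S,6R)-5-acetyl-6-formyl-2-methylcyclohex-2-en-1-yl acetate | O=C[C@@H]1[C@@H](C(C)=O)CC=C(C)[C@@H]1OC(C)=O | intermediate
7 | (1R,2R,6S)-2-acetoxy-6-acetyl-3-methylcyclohex-3-ene-1-carboxylic acid | OC(=O)[C@@H]1[C@@H](C(C)=O)CC=C(C)[C@@H]1OC(C)=O | intermediate
8 | (1R,2R,6S)-6-acetyl-2-hydroxy-3-methylcyclohex-3-ene-1-carboxylic acid | OC(=O)[C@@H]1[C@@H](C(C)=O)CC=C(C)[C@@H]1O | intermediate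
9 | (1R,2S,4R,5R,8R)-2-acetyl-8-hydroxy-4-iodo-5-methyl-6-oxabicyclo[3.2.1]octan-7-one | O=C2[C@@H]1[C@@H](C(C)=O)C[C@@H](I)[C@](C)(O2)[C@@H]1O | intermediate
10 | (1R,2S,5S,8R)-2-acetyl-8-hydroxy-5-methyl-6-oxabicyclo[3.2.1]octan-7-one | O=C2[C@@H]1[C@@H](C(C)=O)CC[C@](C)(O2)[C@@H]1O | intermediate
11 | (1R,2S,5S,8R)-8-hydroxy-5-methyl-2-(prop-1-en-2-yl)-6-oxabicyclo[3.2.1]octan-7-one | O=C2[C@@H]1[C@@H](C(C)=C)CC[C@](C)(O2)[C@@H]1O | intermediate
12 | (1R,2S,5S)-5-methyl-2-(prop-1-en-2-yl)-6-oxabicyclo[3.2.1]octane-7,8-dione | O=C2[C@@H]1[C@@H](C(C)=C)CC[C@](C)(O2)C1=O | intermediate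
13 | (1S,2S,3S,4S)-3-(hydroxymethyl)-1-methyl-4-(prop-1-en-2-yl)cyclohexane-1,2-diol | OC[C@@H]1[C@@H](C(C)=C)CC[C@](C)(O)[C@H]1O | intermediate
14 | (1S,2S,3R,4S)-3-(iodomethyl)-1-methyl-4-(prop-1-en-2-yl)cyclohexane-1,2-diol | IC[C@@H]1[C@@H](C(C)=C)CC[C@](C)(O)[C@H]1O | intermediate
15 | [(1S,2S,3R,4S)-3-(iodomethyl)-1-methyl-4-(prop-1-en-2-yl)cyclohexane-1,2-diyl]bis(oxy)bis(triethylsilane) | IC[C@@H]1[C@@H](C(C)=C)CC[C@](C)(O[Si](CC)(CC)CC)[C@H]1O[Si](CC)(CC)CC | intermediate
16 | (S)-cyclohex-3-ene-1-carboxylic acid | OC(=O)[C@H]1CCC=CC1 | starting material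
17 | (1S,4S,5S)-4-bromo-6-oxabicyclo[3.2.1]octan-7-one | O=C2[C@H]1CC[C@H](Br)[C@H](C1)O2 | intermediate
18 | [(1S,3S,4S)-4-bromo-3-hydroxycyclohexyl](morpholin-4-yl)methanone | O=C(N1CCOCC1)[C@H]1CC[C@H](Br)[C@@H](O)C1 | intermediate
19 | [(1S,3S,6R)-7-oxabicyclo[4.1.0]heptan-3-yl](morpholin-4-yl)methanone | O=C(N1CCOCC1)[C@H]1CC[C@H]2O[C@H]2C1 | intermediate
20 | [(1S,3R,4R)-3-bromo-4-hydroxycyclohexyl](morpholin-4-yl)methanone | O=C(N1CCOCC1)[C@H]1CC[C@@H](O)[C@H](Br)C1 | intermediate
21 | (2R,4S)-2-bromo-4-(morpholine-4-carbonyl)cyclohexan-1-one | O=C(N1CCOCC1)[C@H]1CCC(=O)[C@H](Br)C1 | intermediate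
22 | 1-[(1S,3R,4S)-3-bromo-4-hydroxy-4-methylcyclohexyl]ethan-1-one | CC(=O)[C@H]1CC[C@](C)(O)[C@H](Br)C1 | intermediate
23 | 1-[(1R,3R,4S)-3-bromo-4-hydroxy-4-methylcyclohexyl]ethan-1-one | CC(=O)[C@@H]1CC[C@](C)(O)[C@H](Br)C1 | intermediate
24 | 1-[(1R,3R,4S)-3-bromo-4-methyl-4-(trimethylsilyloxy)cyclohexyl]ethan-1-one | CC(=O)[C@@H]1CC[C@](C)(O[Si](C)(C)C)[C@H](Br)C1 | intermediate
25 | 1-[(1R,3R,4S)-3-bromo-4-methyl-4-(trimethylsilyloxy)cyclohexyl]ethenyl trifluoromethanesulfonate | C=C(OS(=O)(=O)C(F)(F)F)[C@@H]1CC[C@](C)(O[Si](C)(C)C)[C@H](Br)C1 | intermediate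
26 | {[(1R,2S,3S,6S)-3-methyl-6-(prop-1-en-2-yl)-2,3-bis(triethylsilyloxy)cyclohexyl]methyl}zinc iodide | I[Zn]C[C@@H]1[C@@H](C(C)=C)CC[C@](C)(O[Si](CC)(CC)CC)[C@H]1O[Si](CC)(CC)CC | intermediate
27 | tris-silyl ether of the target (C11-OSiEt3, C12-OSiEt3, C16-OSiMe3) | C=C(C[C@@H]1[C@@H](C(=C)C)CC[C@](C)(O[Si](CC)(CC)CC)[C@H]1O[Si](CC)(CC)CC)[C@@H]1CC[C@](C)(O[Si](C)(C)C)[C@H](Br)C1 | intermediate
28 | (1S,2S,3R,4S)-3-{2-[(1R,3R,4S)-3-bromo-4-hydroxy-4-methylcyclohexyl]prop-2-en-1-yl}-1-methyl-4-(prop-1-en-2-yl)cyclohexane-1,2-diol | C=C(C[C@@H]1[C@@H](C(=C)C)CC[C@](C)(O)[C@H]1O)[C@@H]1CC[C@](C)(O)[C@H](Br)C1 | target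

Total step count: 22.
Longest linear sequence: 13 steps (steps 2 to 12, then 21 and 22).

**Steps most likely to fail**

Step 3. The uncatalysed cycloaddition of the doubly activated dienophile may compete with the iminium pathway, and the catalyst may also condense with the ketone; either process would erode enantiomeric purity and regiocontrol. The fallback keeps the same two bonds but moves the activation to a chelating imide. It sets out from diene 2 and commercial (E)-4-oxopent-2-enoic acid (CC(=O)/C=C/C(O)=O). The acid is converted through its pivaloyl mixed anhydride and N-lithio-oxazolidin-2-one into 3-[(E)-4-oxopent-2-enoyl]-1,3-oxazolidin-2-one F1. A divalent copper bis(oxazoline) Lewis acid, [Cu((R,R)-tBu-box)](SbF6)2 (ligand enantiomer chosen so that the C4 si face is open), binds the imide as a chelate and catalyses its Diels–Alder reaction with 2 to give (1R,5S,6R)-5-acetyl-2-methyl-6-(2-oxo-1,3-oxazolidine-3-carbonyl)cyclohex-2-en-1-yl acetate F2. LiOH/H2O2 followed by LiOH cleaves the imide and the acetate, and the route is rejoined at hydroxy acid 8.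

Step 18. The equilibrium between the C13 epimers may not lie far enough on the side of 23, and prolonged acid may dehydrate the tertiary alcohol. The fallback replaces equilibration of a ketone by a covalent trap that only the cis epimer can enter. It sets out from bromoketone 21. One equivalent of MeMgBr at −78 °C adds only to the ring ketone and gives [(1S,3R,4S)-3-bromo-4-hydroxy-4-methylcyclohexyl](morpholin-4-yl)methanone F3. DIBAL-H at −78 °C reduces the morpholine amide to (1S,3R,4S)-3-bromo-4-hydroxy-4-methylcyclohexane-1-carbaldehyde F4. Camphorsulfonic acid in MeOH/HC(OMe)3 epimerises the aldehyde, and only the epimer with C13 cis to the C16 hydroxyl can close, so the material should drain into (1S,4R,6R)-6-bromo-3-methoxy-1-methyl-2-oxabicyclo[2.2.2]octane F5. mCPBA/BF3·OEt2 oxidises this acetal to (1S,4R,6R)-6-bromo-1-methyl-2-oxabicyclo[2.2.2]octan-3-one F6, in which C13 is locked as a bridgehead. One equivalent of MeLi at −78 °C opens the lactone to hydroxy ketone 23, where the route is rejoined.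

Step 21. Zinc insertion into the beta-branched iodide may be slow or end in protodezincation, and transmetalation to the hindered alkenylpalladium may lose out to beta-hydride elimination. The fallback changes the nucleophile from zinc to boron (B-alkyl Suzuki–Miyaura coupling). It sets out from iodide 15: t-BuLi (2.1 equiv, Et2O, −78 °C) followed by B-methoxy-9-borabicyclo[3.3.1]nonane gives lithium B-methoxy-B-{[(1R,2S,3S,6S)-3-methyl-6-(prop-1-en-2-yl)-2,3-bis(triethylsilyloxy)cyclohexyl]methyl}-9-borabicyclo[3.3.1]nonanate F7. This is coupled with triflate 25 (PdCl2(dppf), aq. K3PO4, DMF, rt), and the route is rejoined at 27.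

**Further compounds**
F1 | step 3 | 3-[(E)-4-oxopent-2-enoyl]-1,3-oxazolidin-2-one | CC(=O)/C=C/C(=O)N1CCOC1=O
F2 | step 3 | (1R,5S,6R)-5-acetyl-2-methyl-6-(2-oxo-1,3-oxazolidine-3-carbonyl)cyclohex-2-en-1-yl acetate | O=C(N2CCOC2=O)[C@@H]1[C@@H](C(C)=O)CC=C(C)[C@@H]1OC(C)=O
F3 | step 18 | [(1S,3R,4S)-3-bromo-4-hydroxy-4-methylcyclohexyl](morpholin-4-yl)methanone | O=C(N1CCOCC1)[C@H]1CC[C@](C)(O)[C@H](Br)C1
F4 | step 18 | (1S,3R,4S)-3-bromo-4-hydroxy-4-methylcyclohexane-1-carbaldehyde | O=C[C@H]1CC[C@](C)(O)[C@H](Br)C1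
F5 | step 18 | (1S,4R,6R)-6-bromo-3-methoxy-1-methyl-2-oxabicyclo[2.2.2]octane | COC1O[C@@]2(C)CC[C@@H]1C[C@H]2Br
F6 | step 18 | (1S,4R,6R)-6-bromo-1-methyl-2-oxabicyclo[2.2.2]octan-3-one | O=C1O[C@@]2(C)CC[C@@H]1C[C@H]2Br
F7 | step 21 | lithium B-methoxy-B-{[(1R,2S,3S,6S)-3-methyl-6-(prop-1-en-2-yl)-2,3-bis(triethylsilyloxy)cyclohexyl]methyl}-9-borabicyclo[3.3.1]nonanate | [Li+].CO[B-]1(C[C@@H]2[C@@H](C(C)=C)CC[C@](C)(O[Si](CC)(CC)CC)[C@H]2O[Si](CC)(CC)CC)C2CCCC1CCC2
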